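**Plan**
- Retrosynthesis (isoflavone numbering): the O1–C2 bond of the pyranone is cut first, then C4a–C4 and C4–C3 together, and last the C1'–vinyl and C5'–prenyl bonds of ring B.
- Enabling feature: the C4 carbonyl sits between C4a of ring A and C3, and C3 is the β-carbon of the O1–C2=C3 enol unit that carries ring B. C4 can therefore be carbon monoxide placed between an aryl iodide carbon and the nucleophilic carbon of a ring-B enol ether.
- Forward: ring A is prepared as a symmetric 2-iodophloroglucinol tris-silyl ether (2 steps) and ring B as an (E)-β-ethoxystyrene (5 steps, prenyl by Claisen rearrangement, enol ether by Suzuki coupling). A palladium carbonylation joins the two with CO without closing a ring; fluoride then frees the phenols and closes ring C, the only ring made.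
- Stereochemistry: the target has no stereocentre and is achiral. The only stereo-element on the way, the enol ether geometry, comes from a stereoretentive coupling and disappears on ring closure.

Key step: step 8

Remarks on the chemistry (assumptions):
- The target is achiral, so no enantioselective step is needed.
- Silyl ethers are used on all phenols. An ortho alkoxymethyl ether could capture the aroyl electrophile of step 8 intramolecularly, and fluoride deprotection avoids acid that could cyclise the ortho-prenylphenol to a chroman.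
- The alkoxy group of the enol ether is lost in the last step, so the ethoxy compound is used; its boronate 11 and the phenol 4 are taken as commercially available.

**Route**

Step 1
Reactants: 1 phloroglucinol
Product: 2 1,3,5-tris(tert-butyldimethylsilyloxy)benzene
Conditions: TBSCl, imidazole, DMF, rt
Reagents that add atoms: tert-butyldimethylsilyl chloride, CC(C)(C)[Si](C)(C)Cl
Why: Imidazole-promoted O-silylation of phenols converts the three equivalent hydroxyl groups into silyl ethers that should survive the carbonylation and fall to fluoride at the end.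

Step 2
Reactants: 2 1,3,5-tris(tert-butyldimethylsilyloxy)benzene
Product: 3 2-iodo-1,3,5-tris(tert-butyldimethylsilyloxy)benzene
Conditions: NIS (1 equiv), MeCN/CH2Cl2, 0 °C to rt, dark
Reagents that add atoms: N-iodosuccinimide, O=C1CCC(=O)N1I
Why: Electrophilic aromatic iodination should be easy on an arene activated by three silyloxy groups, the three free positions are equivalent, and the first iodine shields and deactivates the ring against a second substitution.

Step 3
Reactants: 4 4-bromo-2-methoxyphenol, 5 3-chloro-3-methylbut-1-yne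
Product: 6 4-bromo-2-methoxy-1-[(2-methylbut-3-yn-2-yl)oxy]benzene
Conditions: DBU, CuCl2·2H2O (cat.), MeCN, 0 °C
Reagents that add atoms: none
Why: Copper-catalysed O-propargylation of a phenol with a tertiary propargylic chloride is the standard entry to aryl 1,1-dimethylpropargyl ethers, which a plain SN2 alkylation cannot give.

Step 4
Reactants: 6 4-bromo-2-methoxy-1-[(2-methylbut-3-yn-2-yl)oxy]benzene
Product: 7 4-bromo-2-methoxy-1-[(2-methylbut-3-en-2-yl)oxy]benzene
Conditions: H2 (1 atm), Pd/CaCO3 (Pb-poisoned), quinoline, EtOAc, rt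
Reagents that add atoms: none
Why: Lindlar semihydrogenation should stop at the terminal alkene on the poisoned catalyst and leave the aryl bromide and the ether untouched.

Step 5
Reactants: 7 4-bromo-2-methoxy-1-[(2-methylbut-3-en-2-yl)oxy]benzene
Product: 9 4-bromo-2-methoxy-6-(3-methylbut-2-en-1-yl)phenol, via Claisen dienone 8 (not isolated)
Conditions: PhNEt2, 150 °C
Reagents that add atoms: none
Why: The aromatic Claisen rearrangement, a [3,3]-sigmatropic shift, should deliver the 1,1-dimethylallyl group with allylic inversion as a prenyl group to C6, the only free ortho position (the para position carries bromine), after which dienone 8 tautomerises to the phenol.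

Step 6
Reactants: 9 4-bromo-2-methoxy-6-(3-methylbut-2-en-1-yl)phenol
Product: 10 [4-bromo-2-methoxy-6-(3-methylbut-2-en-1-yl)phenoxy]tri(propan-2-yl)silane
Conditions: TIPSCl, imidazole, DMF, 40 °C
Reagents that add atoms: triisopropylsilyl chloride, CC(C)[Si](Cl)(C(C)C)C(C)C
Why: Silylation of the phenol as a hindered triisopropylsilyl ether is chosen because it should withstand the aqueous base of the cross-coupling and the carbonylation, yet leave with fluoride together with the other silyl groups.

Step 7
Reactants: 10 [4-bromo-2-methoxy-6-(3-methylbut-2-en-1-yl)phenoxy]tri(propan-2-yl)silane, 11 2-[(E)-2-ethoxyethenyl]-4,4,5,5-tetramethyl-1,3,2-dioxaborolane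
Product: 12 {4-[(E)-2-ethoxyethenyl]-2-methoxy-6-(3-methylbut-2-en-1-yl)phenoxy}tri(propan-2-yl)silane
Conditions: Pd(dppf)Cl2 (cat.), K3PO4, dioxane/H2O, 80 °C; non-acidic work-up
Reagents that add atoms: none
Why: Suzuki–Miyaura coupling of an aryl bromide with an alkenylboronate proceeds with retention of alkene geometry, so the E enol ether should result as a single isomer, and the basic medium protects the acid-labile enol ether.

Step 8
Reactants: 3 2-iodo-1,3,5-tris(tert-butyldimethylsilyloxy)benzene, 12 {4-[(E)-2-ethoxyethenyl]-2-methoxy-6-(3-methylbut-2-en-1-yl)phenoxy}tri(propan-2-yl)silane, 13 carbon monoxide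
Product: 15 (E)-3-ethoxy-2-[3-methoxy-5-(3-methylbut-2-en-1-yl)-4-(triisopropylsilyloxy)phenyl]-1-[2,4,6-tris(tert-butyldimethylsilyloxy)phenyl]prop-2-en-1-one, via aroyl iodide 14 (not isolated)
Conditions: Pd(PtBu3)2 (cat.), CO (5 bar), iPr2NEt, MeCN/toluene, 60 °C
Reagents that add atoms: none
Why: Proposed new method: Pd(0)/PtBu3 inserts into the C–I bond of 3, CO insertion gives the aroyl-palladium iodide, and the bulky phosphine under CO pressure releases it reversibly as aroyl iodide 14, whose acylium character is raised by the three silyloxy donors; enol ether 12 attacks this electrophile through the carbon that bears ring B to give an oxygen-stabilised oxocarbenium ion, and the amine removes the doubly activated α-proton, so that C4a–C4 and C4–C3 form in one operation. The closest known reaction types are the palladium-catalysed carbonylative Heck coupling of aryl halides with alkyl vinyl ethers to β-alkoxy enones and the palladium-catalysed carbonylative C–H acylation of electron-rich heteroarenes through aroyl iodides formed in situ; neither has been shown on a 1,2-disubstituted β-aryl enol ether. No ring closes and no stereocentre forms; the enone double bond is expected as the E isomer (ethoxy anti to the carbonyl) because the proton is lost under thermodynamic control, and its geometry has no bearing on the later ring closure. The step needs acylation at the aryl-bearing carbon and not at the oxygen-bearing one: the oxygen lone pair makes the aryl-bearing carbon the nucleophilic terminus in an outer-sphere attack, while a migratory insertion into the aroyl–palladium bond, which could place the acyl group on the other carbon, is disfavoured by the bulky ligand and the CO-saturated metal. It also needs CO insertion to outrun direct arylation, which the two ortho silyloxy groups secure by slowing alkene insertion into the aryl–palladium bond, and the symmetric iodide leaves no regiochemical question on ring A.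

Step 9
Reactants: 15 (E)-3-ethoxy-2-[3-methoxy-5-(3-methylbut-2-en-1-yl)-4-(triisopropylsilyloxy)phenyl]-1-[2,4,6-tris(tert-butyldimethylsilyloxy)phenyl]prop-2-en-1-one
Product: 17 2'-deoxypiscerythrone, via tetraphenol enone 16 (not isolated)
Conditions: TBAF, AcOH, THF, 0 °C to 40 °C
Reagents that add atoms: none
Why: Buffered fluoride should cleave the four aryl silyl ethers, and one of the two equivalent ortho phenols of ring A then adds to C2 of the β-ethoxy enone and expels ethanol (6-endo oxa-Michael addition–elimination), the standard chromone closure of a 2-hydroxyaryl β-alkoxyvinyl ketone, with no acid strong enough to cyclise the ortho-prenylphenol.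

**Compound list**

1 | phloroglucinol (benzene-1,3,5-triol) | Oc1cc(O)cc(O)c1 | starting material
2 | 1,3,5-tris(tert-butyldimethylsilyloxy)benzene | CC(C)(C)[Si](C)(C)Oc1cc(O[Si](C)(C)C(C)(C)C)cc(O[Si](C)(C)C(C)(C)C)c1 | intermediate
3 | 2-iodo-1,3,5-tris(tert-butyldimethylsilyloxy)benzene | CC(C)(C)[Si](C)(C)Oc1cc(O[Si](C)(C)C(C)(C)C)c(I)c(O[Si](C)(C)C(C)(C)C)c1 | intermediate
4 | 4-bromo-2-methoxyphenol | COc1cc(Br)ccc1O | starting material
5 | 3-chloro-3-methylbut-1-yne | CC(C)(Cl)C#C | starting material
6 | 4-bromo-2-methoxy-1-[(2-methylbut-3-yn-2-yl)oxy]benzene | COc1cc(Br)ccc1OC(C)(C)C#C | intermediate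
7 | 4-bromo-2-methoxy-1-[(2-methylbut-3-en-2-yl)oxy]benzene | COc1cc(Br)ccc1OC(C)(C)C=C | intermediate
8 | 4-bromo-2-methoxy-6-(3-methylbut-2-en-1-yl)cyclohexa-2,4-dien-1-one (racemic, not isolated) | O=C1C(OC)=CC(Br)=CC1CC=C(C)C | intermediate
9 | 4-bromo-2-methoxy-6-(3-methylbut-2-en-1-yl)phenol | COc1cc(Br)cc(CC=C(C)C)c1O | intermediate
10 | [4-bromo-2-methoxy-6-(3-methylbut-2-en-1-yl)phenoxy]tri(propan-2-yl)silane | COc1cc(Br)cc(CC=C(C)C)c1O[Si](C(C)C)(C(C)C)C(C)C | intermediate
11 | 2-[(E)-2-ethoxyethenyl]-4,4,5,5-tetramethyl-1,3,2-dioxaborolane | CCO/C=C/B1OC(C)(C)C(C)(C)O1 | starting material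
12 | {4-[(E)-2-ethoxyethenyl]-2-methoxy-6-(3-methylbut-2-en-1-yl)phenoxy}tri(propan-2-yl)silane | CCO/C=C/c1cc(OC)c(O[Si](C(C)C)(C(C)C)C(C)C)c(CC=C(C)C)c1 | intermediate
13 | carbon monoxide | [C-]#[O+] | starting material
14 | 2,4,6-tris(tert-butyldimethylsilyloxy)benzoyl iodide (not isolated) | CC(C)(C)[Si](C)(C)Oc1cc(O[Si](C)(C)C(C)(C)C)c(C(=O)I)c(O[Si](C)(C)C(C)(C)C)c1 | intermediate
15 | (E)-3-ethoxy-2-[3-methoxy-5-(3-methylbut-2-en-1-yl)-4-(triisopropylsilyloxy)phenyl]-1-[2,4,6-tris(tert-butyldimethylsilyloxy)phenyl]prop-2-en-1-one | CCO/C=C(/C(=O)c1c(O[Si](C)(C)C(C)(C)C)cc(O[Si](C)(C)C(C)(C)C)cc1O[Si](C)(C)C(C)(C)C)c1cc(OC)c(O[Si](C(C)C)(C(C)C)C(C)C)c(CC=C(C)C)c1 | intermediate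
16 | (E)-3-ethoxy-2-[4-hydroxy-3-methoxy-5-(3-methylbut-2-en-1-yl)phenyl]-1-(2,4,6-trihydroxyphenyl)prop-2-en-1-one (not isolated) | CCO/C=C(/C(=O)c1c(O)cc(O)cc1O)c1cc(OC)c(O)c(CC=C(C)C)c1 | intermediate
17 | 2'-deoxypiscerythrone, 5,7-dihydroxy-3-[4-hydroxy-3-methoxy-5-(3-methylbut-2-en-1-yl)phenyl]-4H-chromen-4-one | COc1cc(-c2coc3cc(O)cc(O)c3c2=O)cc(CC=C(C)C)c1O | target

**Count**
Total steps: 9. Longest linear sequence: 7 (steps 3 to 9, from 4 to 17).

**Steps most likely to fail**

Step 8. The acyl group may be delivered to the oxygen-bearing carbon through migratory insertion, the hindered aroyl electrophile may fail to engage the disubstituted enol ether, or the hydrogen iodide formed may destroy the enol ether before it is acylated. The fallback uses known deoxybenzoin chemistry; it sets out from 12 and 3 and returns at 17.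
- Enol ether 12 is hydrolysed with dilute aqueous HCl in THF to 2-[3-methoxy-5-(3-methylbut-2-en-1-yl)-4-(triisopropylsilyloxy)phenyl]acetaldehyde F1.
- Iodide 3 is converted by iodine–magnesium exchange (iPrMgCl·LiCl, THF, −20 °C) into 2,4,6-tris(tert-butyldimethylsilyloxy)phenylmagnesium chloride F2.
- F2 is added to F1 in the presence of LaCl3·2LiCl to suppress enolisation and quenched cold to avoid silyl migration. This should give racemic 2-[3-methoxy-5-(3-methylbut-2-en-1-yl)-4-(triisopropylsilyloxy)phenyl]-1-[2,4,6-tris(tert-butyldimethylsilyloxy)phenyl]ethan-1-ol F3.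
- Dess–Martin oxidation would give the deoxybenzoin 2-[3-methoxy-5-(3-methylbut-2-en-1-yl)-4-(triisopropylsilyloxy)phenyl]-1-[2,4,6-tris(tert-butyldimethylsilyloxy)phenyl]ethan-1-one F4.
- Condensation with N,N-dimethylformamide dimethyl acetal at 90 °C supplies C2 as (E)-3-(dimethylamino)-2-[3-methoxy-5-(3-methylbut-2-en-1-yl)-4-(triisopropylsilyloxy)phenyl]-1-[2,4,6-tris(tert-butyldimethylsilyloxy)phenyl]prop-2-en-1-one F5.
- TBAF/AcOH in THF with gentle warming would desilylate F5 to (E)-3-(dimethylamino)-2-[4-hydroxy-3-methoxy-5-(3-methylbut-2-en-1-yl)phenyl]-1-(2,4,6-trihydroxyphenyl)prop-2-en-1-one F6, which closes the pyranone with loss of dimethylamine to give 17.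

Step 5. The tertiary allyl ether may fragment to the phenol and isoprene, or the ortho-prenylphenol may cyclise further to a chroman at the rearrangement temperature. The fallback builds the prenyl group in two stages; it sets out from 4 and returns at 9, replacing steps 3 to 5.
- Phenol 4 is O-allylated (allyl bromide, K2CO3, acetone) to 4-bromo-2-methoxy-1-(prop-2-en-1-yloxy)benzene F7.
- Thermal Claisen rearrangement (PhNEt2, 190 °C) passes through 4-bromo-2-methoxy-6-(prop-2-en-1-yl)cyclohexa-2,4-dien-1-one F8 and should give 4-bromo-2-methoxy-6-(prop-2-en-1-yl)phenol F9.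
- Olefin cross-metathesis of F9 with excess 2-methylbut-2-ene (Ru–NHC benzylidene catalyst, CH2Cl2, 40 °C) converts the allyl group into the prenyl group of 9.

Step 2. Over-iodination or loss of silyl groups from the very electron-rich arene may occur through traces of acid. The fallback reverses the order of halogenation and protection; it sets out from 1 and returns at 3.
- Phloroglucinol 1 is mono-iodinated as the free triol (I2, NaHCO3, aqueous THF, 0 °C) to 2-iodobenzene-1,3,5-triol F10.
- F10 is silylated at once (TBSCl, imidazole, DMF) to give 3.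

**Further compounds**
F1 | step 8 | 2-[3-methoxy-5-(3-methylbut-2-en-1-yl)-4-(triisopropylsilyloxy)phenyl]acetaldehyde | O=CCc1cc(OC)c(O[Si](C(C)C)(C(C)C)C(C)C)c(CC=C(C)C)c1
F2 | step 8 | 2,4,6-tris(tert-butyldimethylsilyloxy)phenylmagnesium chloride | CC(C)(C)[Si](C)(C)Oc1cc(O[Si](C)(C)C(C)(C)C)c([Mg]Cl)c(O[Si](C)(C)C(C)(C)C)c1
F3 | step 8 | racemic 2-[3-methoxy-5-(3-methylbut-2-en-1-yl)-4-(triisopropylsilyloxy)phenyl]-1-[2,4,6-tris(tert-butyldimethylsilyloxy)phenyl]ethan-1-ol | CC(C)(C)[Si](C)(C)Oc1cc(O[Si](C)(C)C(C)(C)C)c(C(O)Cc2cc(OC)c(O[Si](C(C)C)(C(C)C)C(C)C)c(CC=C(C)C)c2)c(O[Si](C)(C)C(C)(C)C)c1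
F4 | step 8 | 2-[3-methoxy-5-(3-methylbut-2-en-1-yl)-4-(triisopropylsilyloxy)phenyl]-1-[2,4,6-tris(tert-butyldimethylsilyloxy)phenyl]ethan-1-one | CC(C)(C)[Si](C)(C)Oc1cc(O[Si](C)(C)C(C)(C)C)c(C(=O)Cc2cc(OC)c(O[Si](C(C)C)(C(C)C)C(C)C)c(CC=C(C)C)c2)c(O[Si](C)(C)C(C)(C)C)c1
F5 | step 8 | (E)-3-(dimethylamino)-2-[3-methoxy-5-(3-methylbut-2-en-1-yl)-4-(triisopropylsilyloxy)phenyl]-1-[2,4,6-tris(tert-butyldimethylsilyloxy)phenyl]prop-2-en-1-one | CN(C)/C=C(/C(=O)c1c(O[Si](C)(C)C(C)(C)C)cc(O[Si](C)(C)C(C)(C)C)cc1O[Si](C)(C)C(C)(C)C)c1cc(OC)c(O[Si](C(C)C)(C(C)C)C(C)C)c(CC=C(C)C)c1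
F6 | step 8 | (E)-3-(dimethylamino)-2-[4-hydroxy-3-methoxy-5-(3-methylbut-2-en-1-yl)phenyl]-1-(2,4,6-trihydroxyphenyl)prop-2-en-1-one | CN(C)/C=C(/C(=O)c1c(O)cc(O)cc1O)c1cc(OC)c(O)c(CC=C(C)C)c1
F7 | step 5 | 4-bromo-2-methoxy-1-(prop-2-en-1-yloxy)benzene | C=CCOc1ccc(Br)cc1OC
F8 | step 5 | racemic 4-bromo-2-methoxy-6-(prop-2-en-1-yl)cyclohexa-2,4-dien-1-one | O=C1C(OC)=CC(Br)=CC1CC=C
F9 | step 5 | 4-bromo-2-methoxy-6-(prop-2-en-1-yl)phenol | C=CCc1cc(Br)cc(OC)c1O
F10 | step 2 | 2-iodobenzene-1,3,5-triol | Oc1cc(O)c(I)c(O)c1
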